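All runs are simulated with made-up constants.

Your ash run left 69.6% of its starting material at 20.0 h. Start from that leftover.

- ash: starting material 20 mM; coupling partner 54 mM; initiator 0.18 mM; run made earlier
- flask: starting material 20 mM; coupling partner 36.0 mM; initiator 0.18 mM; time 2.5 d

ash run (percent of the starting material charged)

| time / h | product / % | starting material / % |
|---|---|---|
| 1.33 | 2.6 | 98.8 |
| 4.00 | 5.3 | 95.5 |
| 6.00 | 9.2 | 90.2 |
| 10.0 | 17.6 | 83.1 |
| 15.0 | 23.3 | 75.8 |
| 20.0 | 30.6 | 69.6 |

(each reading ± 1 percentage point)

- what is said of product includes idle adduct
- the numbers in the tables scatter with a standard deviation of 1 percentage point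
- candidate steps: starting material + second chain carrier -> released group + first chain carrier; first chain carrier -> ended carrier; initiator -> 2 initiating radical; 2 second chain carrier -> ended chains; starting material + initiating radical -> capped initiator + first chain carrier; coupling partner + first chain carrier -> product + second chain carrier; coupling partner <-> dormant form; coupling partner + product <-> idle adduct

1. amount of product in percent of the starting material charged, at 3.0 h, 15 h and 2.5 d

How fast does the ash run turn over? Define the turnover rate as the fraction of the remaining starting material used per hour: 0.0181 h⁻¹, a pseudo-first-order constant read from one reading. Rate times time counts turnovers, and the share converted is one minus e to the minus count. At 10.0 h this gives 16.6% converted, and the ash run reads 17.6% of product.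

Does the flask have enough partner? At the ash rate it counts 1.09 turnovers in 2.5 d. At one partner for each starting material reacted, that takes 13.3 mM of coupling partner, and the flask charges 36.0 mM. By the charge, starting material is the limiting reagent.

Does the turnover rate follow the partner? The ash run has one partner charge, so I do not read this from it. If second chain carriers end in pairs, the rate ignores partner, and the count gives 66.2% for the flask. If first chain carriers do the ending, the rate scales by 0.667, and the same count gives 51.6% for the flask. Both endings are candidates, so as a judgement, not a rate law, I scale the ash rate by the square root of the partner ratio: 0.0148 h⁻¹. My course for the flask is 4.34%, 19.9% and 58.9%.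

The forecast gives 4.5%, 20% and 57%, leaning “slightly toward weak partner dependence”. My last point is higher.

The flask gives 4.64%, 20.8% and 60.9%.

    starting material + second chain carrier → released group + first chain carrier (k = 1.80 × 10⁷ L mol⁻¹ h⁻¹)
    first chain carrier → ended carrier (k = 280 h⁻¹)
    initiator → 2 initiating radical (k = 0.00240 h⁻¹)
    2 second chain carrier → ended chains (k = 8.00 × 10⁷ L mol⁻¹ s⁻¹)
    starting material + initiating radical → capped initiator + first chain carrier (k = 1.90 × 10⁵ L mol⁻¹ s⁻¹)
    coupling partner + first chain carrier → product + second chain carrier (k = 6.10 × 10⁶ L mol⁻¹ h⁻¹)
    coupling partner ⇌ dormant form (K = 0.120, k = 0.0290 h⁻¹)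
    coupling partner + product ⇌ idle adduct, settled at all times (K = 12.0 L mol⁻¹)

At 2.50 d, the flask's coupling partner stands at 53.3% of its own charge. Read back, the flask counted 0.939 turnovers, an average turnover rate of 0.0157 h⁻¹. That is 0.867 of the ash reading, while the ratio of partner charges is 0.667. At this rate 25.0 d counts 9.42 turnovers, and the flask then holds starting material 0% and product 99.8%.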